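**Retrosynthetic overview**
- The target is read as (2S)-7,4'-dihydroxyflavan-(4β→8)-epiafzelechin-(4β→8)-epiafzelechin (upper unit 2S,4R and 2,4-trans; middle unit 2R,3R,4S; lower unit 2R,3R); the last step is global debenzylation.
- Both interflavan C4–C8 bonds are cut as flavan-4-yl cation plus C8 of a phloroglucinol-type ring A, lower bond first and upper bond second, as in proanthocyanidin chain assembly.
- The epiafzelechin unit (one batch, used twice, once activated at C4 with DDQ) comes from a cis-flavan-4-ol by moving the oxygen from C4 to C3 (flavene, 3-ketone, hydride anti to the aryl group).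
- Ring C of each unit is cut at O1–C2: a 2'-hydroxychalcone closes by chalcone-isomerase-like oxa-Michael addition, run reversibly under asymmetric transfer hydrogenation so that the racemic flavanone drains to one cis-flavan-4-ol; this fixes C2 without a chiral cyclisation catalyst.
- Order of ring formation: ring C of the epiafzelechin unit first (steps 1–2), ring C of the upper flavan second (steps 8–9); rings A and B are bought.

Assumption: the three benzyl ethers used as starting materials (2-hydroxy-4,6-bis(benzyloxy)acetophenone, 4-benzyloxy-2-hydroxyacetophenone, 4-benzyloxybenzaldehyde) are bought as cheap catalog compounds.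

**Route**

Step 1
Reactants: 1 1-[2,4-bis(benzyloxy)-6-hydroxyphenyl]ethanone; 2 4-(benzyloxy)benzaldehyde
Product: 3 (E)-1-[2,4-bis(benzyloxy)-6-hydroxyphenyl]-3-[4-(benzyloxy)phenyl]prop-2-en-1-one
Conditions: KOH (50 % aq), EtOH/THF, 25 °C, 36 h; then aq. HCl
Reagents that add atoms: none
Why: Claisen–Schmidt (crossed aldol) condensation of the methyl ketone with the non-enolisable aldehyde, dehydrating to the conjugated E-enone; no stereocenter is formed.

Step 2
Reactants: 3 (E)-1-[2,4-bis(benzyloxy)-6-hydroxyphenyl]-3-[4-(benzyloxy)phenyl]prop-2-en-1-one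
Product: 5 (2S,4S)-5,7-bis(benzyloxy)-2-[4-(benzyloxy)phenyl]chroman-4-ol, via racemic flavanone 4 (not isolated)
Conditions: DBU (3 equiv), MeCN, 40 °C, 3 h; then RuCl[(S,S)-TsDPEN](p-cymene) (2 mol %), HCO2H (2.5 equiv), 40 °C, 36 h
Reagents that add atoms: none
Why: Proposed new method: DBU closes ring C by reversible 6-endo oxa-Michael addition (the chalcone isomerase reaction), so the two flavanone enantiomers keep interconverting through retro-oxa-Michael ring opening while the (S,S)-TsDPEN ruthenium hydride reduces the (2S)-flavanone much faster (hydride anti to the 2-aryl group, giving the cis alcohol with 4S, as a flavanone 4-reductase would), which sets C2 by dynamic kinetic resolution; closest known reaction type: Noyori–Ikariya transfer-hydrogenative dynamic kinetic resolution of 2-substituted chroman-4-ones by elimination-induced racemisation, and kinetic resolution of flavanones with the same catalysts.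

Step 3
Reactants: 5 (2S,4S)-5,7-bis(benzyloxy)-2-[4-(benzyloxy)phenyl]chroman-4-ol
Product: 6 (2S)-5,7-bis(benzyloxy)-2-[4-(benzyloxy)phenyl]-2H-chromene
Conditions: Burgess reagent (MeO2CN–SO2–NEt3 inner salt, 1.5 equiv), THF, 50 °C, 2 h, dark
Reagents that add atoms: none
Why: Burgess dehydration (syn-elimination of the benzylic sulfamate) gives the conjugated flav-3-ene under neutral conditions, so C2 is untouched and no acid is present that could ionise the C2–O bond.

Step 4
Reactants: 6 (2S)-5,7-bis(benzyloxy)-2-[4-(benzyloxy)phenyl]-2H-chromene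
Product: 8 (2R)-5,7-bis(benzyloxy)-2-[4-(benzyloxy)phenyl]chroman-3-one, via flavene 3,4-epoxide 7 (not isolated)
Conditions: DMDO (1.1 equiv, acetone), CH2Cl2, −40 °C; solvent exchange cold; InCl3 (5 mol %), CH2Cl2, −20 °C
Reagents that add atoms: dimethyldioxirane (DMDO), CC1(C)OO1
Why: Epoxidation anti to the 2-aryl group followed by Meinwald rearrangement (C4–O ionisation to a cation stabilised by the 5,7-dialkoxy ring and O1, then 1,2-hydride shift from C3) gives the 3-ketone as known for 1,2-dihydronaphthalene and 2H-chromene oxides; C2 keeps its geometry and its descriptor changes from S to R only through the priority rules.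

Step 5
Reactants: 8 (2R)-5,7-bis(benzyloxy)-2-[4-(benzyloxy)phenyl]chroman-3-one
Product: 9 (2R,3R)-5,7-bis(benzyloxy)-2-[4-(benzyloxy)phenyl]chroman-3-ol (5,7,4'-tri-O-benzylepiafzelechin)
Conditions: LiBH(s-Bu)3 (1.5 equiv), THF, −78 °C; then H2O
Reagents that add atoms: none
Why: Substrate-controlled ketone reduction in which the bulky hydride attacks anti to the 2-aryl group, so the new OH is cis to it (3R), the standard way from catechin-type to epicatechin-type benzyl ethers.

Step 6
Reactants: 9 (2R,3R)-5,7-bis(benzyloxy)-2-[4-(benzyloxy)phenyl]chroman-3-ol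
Product: 10 (2R,3R,4S)-5,7-bis(benzyloxy)-2-[4-(benzyloxy)phenyl]-4-(2-ethoxyethoxy)chroman-3-ol
Conditions: DDQ (2 equiv), 2-ethoxyethanol (5 equiv), CH2Cl2, 25 °C, 2 h
Reagents that add atoms: 2-ethoxyethanol, CCOCCO
Why: DDQ-mediated benzylic C–H oxidation (hydride abstraction from C4, which is activated by the trioxygenated ring A) and capture of the cation by the alcohol trans to the 3-OH (4S), as established for benzylated epicatechin.

Step 7
Reactants: 10 (2R,3R,4S)-5,7-bis(benzyloxy)-2-[4-(benzyloxy)phenyl]-4-(2-ethoxyethoxy)chroman-3-ol; 9 (2R,3R)-5,7-bis(benzyloxy)-2-[4-(benzyloxy)phenyl]chroman-3-ol (3.5 equiv, excess recovered)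
Product: 11 hexa-O-benzyl epiafzelechin-(4β→8)-epiafzelechin [upper unit 2R,3R,4R; lower unit 2R,3R]
Conditions: TMSOTf (0.2 equiv), CH2Cl2, −78 °C, 30 min; then aq. NaHCO3
Reagents that add atoms: none
Why: Lewis-acid-promoted Friedel–Crafts alkylation that copies proanthocyanidin chain extension: the 4-alkoxy group ionises to the flavan-4-yl cation, and C8 of 9 attacks it trans to the axial 3-OH (4β, descriptor 4R), with excess 9 suppressing oligomers.

Step 8
Reactants: 12 1-[4-(benzyloxy)-2-hydroxyphenyl]ethanone; 2 4-(benzyloxy)benzaldehyde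
Product: 13 (E)-1-[4-(benzyloxy)-2-hydroxyphenyl]-3-[4-(benzyloxy)phenyl]prop-2-en-1-one
Conditions: KOH (50 % aq), EtOH, 25 °C, 24 h; then aq. HCl
Reagents that add atoms: none
Why: Claisen–Schmidt condensation as in step 1, giving the E-enone with no stereocenter.

Step 9
Reactants: 13 (E)-1-[4-(benzyloxy)-2-hydroxyphenyl]-3-[4-(benzyloxy)phenyl]prop-2-en-1-one
Product: 15 (2S,4S)-7-(benzyloxy)-2-[4-(benzyloxy)phenyl]chroman-4-ol, via racemic flavanone 14 (not isolated)
Conditions: DBU (3 equiv), MeCN, 40 °C, 6 h; then RuCl[(S,S)-TsDPEN](p-cymene) (2 mol %), HCO2H (2.5 equiv), 40 °C, 36 h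
Reagents that add atoms: none
Why: Proposed new method: as in step 2, reversible base-mediated oxa-Michael ring closure keeps the flavanone racemising through the open chalcone while the (S,S)-TsDPEN ruthenium hydride selectively reduces the (2S)-enantiomer anti to the aryl group to the cis-(2S,4S) alcohol, so C2 is set by dynamic kinetic resolution; closest known reaction type: transfer-hydrogenative dynamic kinetic resolution of 2-substituted chroman-4-ones by elimination-induced racemisation.

Step 10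
Reactants: 11 hexa-O-benzyl epiafzelechin-(4β→8)-epiafzelechin (2 equiv, excess recovered); 15 (2S,4S)-7-(benzyloxy)-2-[4-(benzyloxy)phenyl]chroman-4-ol
Product: 16 octa-O-benzyl (2S)-7,4'-dihydroxyflavan-(4β→8)-epiafzelechin-(4β→8)-epiafzelechin [upper unit 2S,4R; middle unit 2R,3R,4S; lower unit 2R,3R]
Conditions: Sc(OTf)3 (10 mol %), 4 Å MS, CH2Cl2, −40 to −20 °C
Reagents that add atoms: none
Why: Catalytic dehydrative Friedel–Crafts alkylation in which the 4-OH of 15 leaves as water and the 7-alkoxy-stabilised flavan-4-yl cation is captured by C8 of the upper unit of 11 (the least hindered activated position), with axial attack on the half-chair cation whose 2-aryl group is equatorial placing the new bond trans to that aryl group (4R), as in Friedel–Crafts routes to 2,4-trans-4-arylflavans.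

Step 11
Reactants: 16 octa-O-benzyl (2S)-7,4'-dihydroxyflavan-(4β→8)-epiafzelechin-(4β→8)-epiafzelechin
Product: 17 (2S)-7,4'-dihydroxyflavan-(4β→8)-epiafzelechin-(4β→8)-epiafzelechin (CNP0257624.1)
Conditions: H2 (1 atm), Pd(OH)2/C, THF/MeOH/H2O, 25 °C
Reagents that add atoms: none
Why: Hydrogenolysis of the eight benzyl ethers under the standard conditions for benzylated proanthocyanidins, which leave the interflavan C–C bonds, the ring C ethers and all stereocenters untouched.

**Compound list**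

1 | 1-[2,4-bis(benzyloxy)-6-hydroxyphenyl]ethanone | CC(=O)c1c(O)cc(OCc2ccccc2)cc1OCc1ccccc1 | starting material
2 | 4-(benzyloxy)benzaldehyde | O=Cc1ccc(OCc2ccccc2)cc1 | starting material
3 | (E)-1-[2,4-bis(benzyloxy)-6-hydroxyphenyl]-3-[4-(benzyloxy)phenyl]prop-2-en-1-one | O=C(/C=C/c1ccc(OCc2ccccc2)cc1)c1c(O)cc(OCc2ccccc2)cc1OCc1ccccc1 | intermediate
4 | racemic 5,7-bis(benzyloxy)-2-[4-(benzyloxy)phenyl]chroman-4-one | O=C1CC(c2ccc(OCc3ccccc3)cc2)Oc2cc(OCc3ccccc3)cc(OCc3ccccc3)c21 | intermediate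
5 | (2S,4S)-5,7-bis(benzyloxy)-2-[4-(benzyloxy)phenyl]chroman-4-ol (2,4-cis) | O[C@H]1C[C@@H](c2ccc(OCc3ccccc3)cc2)Oc2cc(OCc3ccccc3)cc(OCc3ccccc3)c21 | intermediate
6 | (2S)-5,7-bis(benzyloxy)-2-[4-(benzyloxy)phenyl]-2H-chromene | C1=C[C@@H](c2ccc(OCc3ccccc3)cc2)Oc2cc(OCc3ccccc3)cc(OCc3ccccc3)c21 | intermediate
7 | (2R,3S,4S)-5,7-bis(benzyloxy)-2-[4-(benzyloxy)phenyl]-3,4-epoxychroman (epoxide oxygen trans to the 2-aryl group) | [C@H]13O[C@@H]3[C@@H](c3ccc(OCc4ccccc4)cc3)Oc2cc(OCc3ccccc3)cc(OCc3ccccc3)c21 | intermediate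
8 | (2R)-5,7-bis(benzyloxy)-2-[4-(benzyloxy)phenyl]chroman-3-one | O=C1[C@@H](c2ccc(OCc3ccccc3)cc2)Oc2cc(OCc3ccccc3)cc(OCc3ccccc3)c2C1 | intermediate
9 | (2R,3R)-5,7-bis(benzyloxy)-2-[4-(benzyloxy)phenyl]chroman-3-ol (5,7,4'-tri-O-benzylepiafzelechin; 2,3-cis) | c1ccc(COc2cc(OCc3ccccc3)c3c(c2)O[C@H](c2ccc(OCc4ccccc4)cc2)[C@H](O)C3)cc1 | intermediate
10 | (2R,3R,4S)-5,7-bis(benzyloxy)-2-[4-(benzyloxy)phenyl]-4-(2-ethoxyethoxy)chroman-3-ol (4-alkoxy group trans to 3-OH) | c1ccc(COc2cc(OCc3ccccc3)c3c(c2)O[C@H](c2ccc(OCc4ccccc4)cc2)[C@H](O)[C@H]3OCCOCC)cc1 | intermediate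
11 | hexa-O-benzyl epiafzelechin-(4β→8)-epiafzelechin [upper unit 2R,3R,4R; lower unit 2R,3R; all six phenols as benzyl ethers; both 3-OH free] | c1ccc(COc2cc(OCc3ccccc3)c3c(c2)O[C@H](c2ccc(OCc4ccccc4)cc2)[C@H](O)[C@H]3c2c(OCc3ccccc3)cc(OCc3ccccc3)c3c2O[C@H](c2ccc(OCc4ccccc4)cc2)[C@H](O)C3)cc1 | intermediate
12 | 1-[4-(benzyloxy)-2-hydroxyphenyl]ethanone | CC(=O)c1ccc(OCc2ccccc2)cc1O | starting material
13 | (E)-1-[4-(benzyloxy)-2-hydroxyphenyl]-3-[4-(benzyloxy)phenyl]prop-2-en-1-one | O=C(/C=C/c1ccc(OCc2ccccc2)cc1)c1ccc(OCc2ccccc2)cc1O | intermediate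
14 | racemic 7-(benzyloxy)-2-[4-(benzyloxy)phenyl]chroman-4-one | O=C1CC(c2ccc(OCc3ccccc3)cc2)Oc2cc(OCc3ccccc3)ccc21 | intermediate
15 | (2S,4S)-7-(benzyloxy)-2-[4-(benzyloxy)phenyl]chroman-4-ol (2,4-cis) | O[C@H]1C[C@@H](c2ccc(OCc3ccccc3)cc2)Oc2cc(OCc3ccccc3)ccc21 | intermediate
16 | octa-O-benzyl (2S)-7,4'-dihydroxyflavan-(4β→8)-epiafzelechin-(4β→8)-epiafzelechin [upper unit 2S,4R; middle unit 2R,3R,4S, same geometry as 4R in 11 (priority change); lower unit 2R,3R] | c5ccccc5COc1ccc([C@@H]2C[C@@H](c3c(OCc5ccccc5)cc(OCc5ccccc5)c4c3O[C@H](c3ccc(OCc5ccccc5)cc3)[C@H](O)[C@H]4c3c(OCc5ccccc5)cc(OCc5ccccc5)c4c3O[C@H](c3ccc(OCc5ccccc5)cc3)[C@H](O)C4)c3ccc(OCc5ccccc5)cc3O2)cc1 | intermediate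
17 | (2S)-7,4'-dihydroxyflavan-(4β→8)-epiafzelechin-(4β→8)-epiafzelechin, CNP0257624.1 [upper unit 2S,4R; middle unit 2R,3R,4S; lower unit 2R,3R] | Oc1ccc([C@@H]2C[C@@H](c3c(O)cc(O)c4c3O[C@H](c3ccc(O)cc3)[C@H](O)[C@H]4c3c(O)cc(O)c4c3O[C@H](c3ccc(O)cc3)[C@H](O)C4)c3ccc(O)cc3O2)cc1 | target

**Step count and risks**

Total step count: 11. Longest linear sequence: 9 steps (steps 1–7, 10, 11); steps 8–9 form the second branch.

Three steps most likely to fail:

Step 2 (the same method is used again in step 9). The risk is that the open chalcone is itself reduced, or that ring opening is too slow and the alcohol forms with low enantiomeric purity. The fallback sets out from 3: close the ring separately (NaOAc, EtOH, reflux) and isolate racemic flavanone 4. Then reduce it under non-racemising conditions (RuCl[(S,S)-TsDPEN](p-cymene), HCO2H/Et3N, EtOAc, 25 °C, stopped near 50 % conversion). This classical kinetic resolution gives 5 together with unreacted (2R)-5,7-bis(benzyloxy)-2-[4-(benzyloxy)phenyl]chroman-4-one F1, which is racemised back to 4 with DBU and recycled; the route is rejoined at 5. For step 9 the same detour sets out from 13, passes isolated 14 and recovered (2R)-7-(benzyloxy)-2-[4-(benzyloxy)phenyl]chroman-4-one F2, and comes back at 15.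

Step 4. The risk is that the very labile epoxide 7 is trapped by nucleophiles or rearranges with ring contraction, or that ketone 8 loses configuration at C2. The fallback sets out from 6: hydroboration and oxidation (BH3·THF, 0 °C; then NaOH, H2O2) put boron on C3 anti to the aryl group and give (2R,3S)-5,7-bis(benzyloxy)-2-[4-(benzyloxy)phenyl]chroman-3-ol F3. Oxidation of F3 with Dess–Martin periodinane (CH2Cl2, 0 °C) comes back to the route at 8.

Step 10. The risk is alkylation at C6 of either unit of 11, or 2,4-cis attack, giving isomer mixtures that are hard to separate at the trimer stage. The fallback changes the order of the two interflavan bonds and sets out from 15 and 9. Couple them (9 in excess, Sc(OTf)3, CH2Cl2, −40 °C) to penta-O-benzyl (2S)-7,4'-dihydroxyflavan-(4β→8)-epiafzelechin F4 and purify the 2,4-trans, C8-linked isomer at this smaller stage. Activate C4 of its epiafzelechin unit with DDQ and 2-ethoxyethanol to penta-O-benzyl (2S)-7,4'-dihydroxyflavan-(4β→8)-4β-(2-ethoxyethoxy)epiafzelechin F5; the diarylmethine C4–H of the upper unit is flanked by the 7-benzyloxy group and ring oxygen of the lower unit, so it is shielded and should be spared. Couple F5 with excess 9 (TMSOTf, CH2Cl2, −78 °C) to come back at 16.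

Further compounds
F1 | step 2 | (2R)-5,7-bis(benzyloxy)-2-[4-(benzyloxy)phenyl]chroman-4-one | O=C1C[C@H](c2ccc(OCc3ccccc3)cc2)Oc2cc(OCc3ccccc3)cc(OCc3ccccc3)c21
F2 | step 2 | (2R)-7-(benzyloxy)-2-[4-(benzyloxy)phenyl]chroman-4-one | O=C1C[C@H](c2ccc(OCc3ccccc3)cc2)Oc2cc(OCc3ccccc3)ccc21
F3 | step 4 | (2R,3S)-5,7-bis(benzyloxy)-2-[4-(benzyloxy)phenyl]chroman-3-ol (2,3-trans) | c1ccc(COc2cc(OCc3ccccc3)c3c(c2)O[C@H](c2ccc(OCc4ccccc4)cc2)[C@@H](O)C3)cc1
F4 | step 10 | penta-O-benzyl (2S)-7,4'-dihydroxyflavan-(4β→8)-epiafzelechin [upper unit 2S,4R; lower unit 2R,3R] | c5ccccc5COc1ccc([C@@H]2C[C@@H](c3c(OCc5ccccc5)cc(OCc5ccccc5)c4c3O[C@H](c3ccc(OCc5ccccc5)cc3)[C@H](O)C4)c3ccc(OCc5ccccc5)cc3O2)cc1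
F5 | step 10 | penta-O-benzyl (2S)-7,4'-dihydroxyflavan-(4β→8)-4β-(2-ethoxyethoxy)epiafzelechin [upper unit 2S,4R; lower unit 2R,3R,4S] | c5ccccc5COc1ccc([C@@H]2C[C@@H](c3c(OCc5ccccc5)cc(OCc5ccccc5)c4c3O[C@H](c3ccc(OCc5ccccc5)cc3)[C@H](O)[C@H]4OCCOCC)c3ccc(OCc5ccccc5)cc3O2)cc1
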